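Start from the amounts in the flask: 0.050 M of L against 0.0750 M of Z. Every D holds two Z, and [Z] at the start falls short of twice [L], so Z is the limiting reagent for D. Z charged over twice L charged, capped at 100 % of L, I call the D ceiling:

ceiling = [Z]₀ / (2 [L]₀) = 75.0 %

common to all: L 0.050 M

| charge | Z | remark | time |
|---|---|---|---|
| blue | 0.10 M | run made earlier |  |
| ochre | 0.17 M | run made earlier |  |
| flask | 0.0750 M |  | 30 min |

| run | time / min | L / % | J / % | D / % |
|---|---|---|---|---|
| blue | 1.33 | 38.8 | 31.8 | 24.1 |
| blue | 4.00 | 14.6 | 21.4 | 50.6 |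
| blue | 6.00 | 9.4 | 15.1 | 56.5 |
| blue | 10.0 | 5.8 | 8.3 | 60.5 |
| blue | 15.0 | 2.9 | 5.0 | 62.0 |
| blue | 20.0 | 2.2 | 2.7 | 61.8 |
| ochre | 1.33 | 19.4 | 27.7 | 47.0 |
| ochre | 4.00 | 2.4 | 6.6 | 69.9 |
| ochre | 6.00 | 1.6 | 2.6 | 67.5 |
| ochre | 10.0 | 0.2 | 0.5 | 58.1 |
| ochre | 15.0 | 0 | 0 | 46.6 |
| ochre | 20.0 | 0 | 1.0 | 40.4 |

(readings scatter by 0.5 percentage points)

* how much L there is at 30 min, in percent of the L charged
* how much J there is at 30 min, in percent of the L charged
* how much D there is at 30 min, in percent of the L charged
* how much E there is at 30 min, in percent of the L charged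

Follow the blue run, whose ceiling is 100 %. In the first instants Z meets L and J together: at 1.33 min L is down to 38.8 % and D already reads 24.1 %. In the middle, at 4.00 min, D reads 50.6 %, and L, J and D add up to 86.6 %, so the remainder sits in forms not read. At the end D in the blue run changes little, reading 60.5 % at 10.0 min and 61.8 % at 20.0 min.

The ochre run has more Z, and there D reads 69.9 % at 4.00 min and 40.4 % at 20.0 min. Of these two runs, the one charged with more Z is the one whose D readings fall. Your flask has a lower ceiling than blue, so I join its end to blue's and take blue's late D as a share of the ceiling, a reading of 0.620: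

D at 30 min ≈ 75.0 % × 0.620 = 46.5 %

This is my figure for D; I give none for L, J or E.

The forecast stands higher on D than my figure: it says 10 % L, 15 % J, 55 % D and 20 % E, holding that the flask “should run short of Z within about 5 minutes”.

The flask gives 10.2 % L, 4.68 % J, 48.7 % D and 5.17 % E.

    L + Z → J (k = 0.240 M⁻¹ s⁻¹)
    Z + J → D (k = 0.260 M⁻¹ s⁻¹)
    Z + D → E (k = 0.0200 M⁻¹ s⁻¹)
    Z ⇌ X (K = 0.550, k = 0.0660 s⁻¹)
    J ⇌ Q (K = 11.0, k = 0.00160 s⁻¹)

Against its ceiling of 75.0 %, D in the flask stands at a share of 0.649, beside the 0.620 read from blue, with 0.498 % of the Z charge left. Now take the neighbour flask, with 0.030 M of L. Z over twice L gives 125 %, above the cap, so its ceiling is 100 % and blue's share gives 62.0 %. At 30 min that neighbour flask holds 55.3 % D, with 11.4 % of its own Z charge left, and 25.4 % E.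

The data come from a simulation from invented constants; the scatter is artificial.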